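A plateau under thermodynamic control holds a pitfall: the percentage looks like the property of the equilibrium. With dissolved partner held, forward and back rates come level when target over starting material equals K[partner], where K is the forward constant over the back constant. That ratio does not contain the charge, so in a plain solution the charge drops out of the percentages.

common to all: gas 200 mM (held)
- north: starting material 2.6 M; the very flask that is asked about, followed so far
- south-east: starting material 1.3 M; run made earlier
- flask: starting material 2.6 M; time 25 h

| run | time / h | target / % | isomer of the product / % | starting material / % |
|---|---|---|---|---|
| north | 3.00 | 95.0 | 2.6 | 2.1 |
| north | 6.00 | 94.8 | 3.4 | 1.1 |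
| north | 10.0 | 95.4 | 3.1 | 1.8 |
| north | 12.0 | 94.6 | 4.4 | 1.3 |
| south-east | 3.00 | 89.4 | 6.7 | 2.9 |
| south-east | 8.00 | 90.0 | 6.8 | 2.6 |
| south-east | 15.0 | 90.5 | 6.6 | 3.8 |
| south-east | 25.0 | 89.8 | 7.0 | 3.2 |

(each reading ± 0.5 percentage points)

- what is said of target includes crystals
- crystals is a solid; its amount is given per volume of the solution
- at the start none of partner is dissolved
- on the list of suspects stand: starting material + partner <-> target; starting material + partner <-> isomer of the product; partner -> decomposed reagent; gas <-> partner; crystals <-> target
- the reaction counts as stopped when no species that holds the starting material changes by six tenths of a point or more over the second half of the time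

1. why nothing more happens at 25 h, or that something still does (forward and back rates have come level / it is still moving)
2. target at 25 h, in percent of the starting material charged
3. isomer of the product at 25 h, in percent of the starting material charged

These readings do not behave so. Take the fraction left, f, the part of the charge read as isomer plus starting material. The south-east run averages f = 9.90% and the north run 4.95%: the north charge is twice the south-east one, and its f is half. The south-east run gives 0.129 M for f times the charge, and this free pool W reads 0.129 M in the north run. A concentration that stays points to a solution standing over crystals: with dissolved target at its solubility and partner held, starting material and isomer keep constant concentrations, and further charge goes into the solid.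

The reckoning made here takes W from the south-east run and divides by the north charge of 2.6 M, which leaves 4.96% and puts target at 95.0%. The isomer's part of the pool, 0.0881 M, gives 3.39%. North target stays between 94.6% and 95.4% up to 12.0 h, so 25 h should read the same.

The forecast says forward and back rates have come level, with target 95% (94.4% to 95.6%) and isomer 3.4% (3% to 3.9%): “Doubling the charge therefore halves those percentages.”

The flask gives 95.1% of target and 3.32% of isomer at 25 h: forward and back rates have come level.

    starting material + partner ⇌ target (K = 30.0 M⁻¹, k = 10.3 M⁻¹ min⁻¹)
    starting material + partner ⇌ isomer of the product (K = 10.8 M⁻¹, k = 6.29 M⁻¹ min⁻¹)
    partner → decomposed reagent (k = 0.00397 min⁻¹)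
    gas ⇌ partner, rate k4*(csat - [partner]) (kL = 0.190 min⁻¹)
    crystals ⇌ target, rate k5*(cs5 - [target]) while solid is left; crystals form when [target] > cs5 (solubility = 0.240 M, k = 2.37 min⁻¹)

The pool of this flask is 0.127 M. The isomer of the product stays so small because of the backward run from isomer of the product to starting material + partner: the simulated run without that step ends at 100% of isomer of the product, not 3.32%. The neighbour flask charged with 1.0 M tests W: the pool read in the south-east run leaves target at 87.1%, and that flask stores 87.3% of target, with crystals still standing at 63.3%.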